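I read these flasks at 4.0 d, so I first ask what has had time to balance.

- south-east: starting complex 0.20 M; incoming ligand 0.210 M; protic impurity 0.0800 M; time 4.0 d
- south-west: starting complex 0.20 M; incoming ligand 0.210 M; protic impurity 0.0400 M; time 4.0 d

    starting complex + incoming ligand ⇌ leaving ligand + complex with one exchanged (K1 = 44, k1 = 3.89 × 10⁻⁴ M⁻¹ s⁻¹)
    complex with two exchanged + incoming ligand ⇌ leaving ligand + complex with three exchanged (K2 = 57.5, k2 = 2.56 × 10⁻⁴ M⁻¹ s⁻¹)
    complex with one exchanged + incoming ligand ⇌ leaving ligand + complex with two exchanged (K3 = 0.25, k3 = 3.63 × 10⁻⁴ M⁻¹ s⁻¹)
    protic impurity + incoming ligand → quenched reagent (k4 = 6.31 × 10⁻⁵ M⁻¹ s⁻¹)

- which of these there is most of at the end, counted by the starting complex in it, south-east (complex with one exchanged / starting complex / complex with two exchanged / complex with three exchanged)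
- which of these there is most of at the end, counted by the starting complex in it, south-west (complex with one exchanged / starting complex / complex with two exchanged / complex with three exchanged)
- amount of the one of these that there is most of at the end, in percent of the starting complex charged, south-east
- amount of the one of these that there is most of at the end, in percent of the starting complex charged, south-west

1. In south-west, at the charged amounts and with the way back not counted, the first exchange has a half-life of 0.098 d, the second 0.11 d and the third 0.15 d, which is short against the time. So, as an estimate, I reckon the complexes as balanced.

2. Free ligand then drops out of the swaps between complexes. Starting complex and complex with two exchanged give two of complex with one exchanged, so [one]²/([start][two]) tends to S = 176, the swap constant: the first exchange constant over the second (the comproportionation constant). Likewise, two of complex with two exchanged give complex with one exchanged and complex with three exchanged, with T = 230.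

3. First way, the ladder. I assume one ligand per complex on average and let u = [two]/[one]. Each complex with three exchanged then leaves two starting complexes behind, and [two] is small, so u = 0.0231. That puts 71.8% in complex with one exchanged, 17.7% in starting complex and 8.81% in complex with three exchanged.

4. Second way, the count. I take the ligand charge less the whole impurity and put one ligand on each complex. This gives 85.0% for south-west and 65.0% for south-east.

5. The two part, and the count cheats. A complex with three exchanged holds three ligands, and I don't expect the impurity to take ligand for its whole charge: at the start of south-west the first exchange, forward step alone, takes ligand 31 times as fast as the quench, and its half-life at the charged amounts is shorter than the quench's 0.61 d. The ladder has no quench, though, and that comparison drifts: the first exchange has a way back, so its net rate falls, while the quench has none.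

6. I commit to complex with one exchanged in both flasks, near the ladder's figure, with south-east somewhat below south-west.

The forecast says complex with one exchanged at 72% for south-east and complex with one exchanged at 76% for south-west: “the singly exchanged complex dominates in both cases”. Unlike my single ladder figure, it separates the flasks.

The simulation gives complex with one exchanged at 70.4% in south-east and complex with one exchanged at 72.5% in south-west, so the forecast stands within its margins.

At the end of south-west, [one]²/([start][two]) stands at 188 against S = 176. The lead of complex with one exchanged is owed to the undoing of the second exchange: with that undoing taken away, south-west ends with 23.4% of it instead of 72.5%. The neighbour of south-west charged with 0.84 M of incoming ligand ends mostly as complex with three exchanged, at 78.4%, and there the same ratio reads 176.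

All constants are those of an exercise; the run is a simulation.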